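**Plan**

1. Locants are those of the target as a 3,4-dihydronaphthalene-2-carbaldehyde: C1 vinylic CH, C2 formyl-bearing carbon, C3 CH(CH2OH), C4 CH(aryl). Ring A is the aromatic ring C4a–C8a and ring B the dihydro ring.
2. Retrosynthesis: after removal of two phenol silyl groups, C1=C2 and C4–C4a are cut together in a [3+3] sense. This gives a protected syringaldehyde (C1 plus ring A) and a C2–C3–C4 lactol, which goes back through alkene cleavage and auxiliary removal to a syn-aldol (C3–C4 bond) of an N-pent-4-enoyl oxazolidinone with protected vanillin.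
3. Enabling feature: C4 is benzylic and para to the C4' oxygen of the guaiacyl ring, so its C–O bond ionizes easily, and it stands 1,3 to C2, the α-carbon of the formyl group. Ring A offers the matching pair: its aldehyde carbon (C1) and the ortho carbon C4a, which is ortho to the C5 methoxy, para to the C7 methoxy, and one of two symmetry-equivalent sites.
4. Forward: the chain is built first (aldol, reduction, cleavage to a 2-aryltetrahydrofuran lactol as a temporary ring). Ring B then closes in one pot by crossed aldol condensation and ring-opening Friedel–Crafts alkylation, and desilylation ends the route.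
5. Stereochemistry: C3 comes from the (S)-4-benzyloxazolidinone in the boron aldol. C4 is erased on ionization and reset trans to C3 in the ring closure, so the carbinol configuration and the lactol anomers do not matter (stereoconvergent).

Key step: step 7

Remark: lactol 8 is drawn as the 5-aryltetrahydrofuran-2-ol; it should equilibrate with the open hydroxy aldehyde and with the isomeric lactol through the primary hydroxyl, and all of these enter step 7 through the same enamine.

**Route**

Step 1
Reactants: 1 (S)-4-benzyloxazolidin-2-one; 2 pent-4-enoyl chloride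
Product: 3 (S)-4-benzyl-3-(pent-4-enoyl)oxazolidin-2-one
Conditions: n-BuLi, THF, −78 °C; then 2, −78 to 0 °C
Reagents that add atoms: none
Why: N-acylation of the lithiated oxazolidinone with an acid chloride is the standard imide formation and touches no stereocenter.

Step 2
Reactants: 4 vanillin
Product: 5 4-(tert-butyldimethylsilyloxy)-3-methoxybenzaldehyde
Conditions: TBSCl, imidazole, DMF, rt
Reagents that add atoms: tert-butyldimethylsilyl chloride, CC(C)(C)[Si](C)(C)Cl
Why: Phenol silylation is routine, leaves the aldehyde free, and the aryl silyl ether should survive the boron aldol, hydride, periodate and acid steps that follow.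

Step 3
Reactants: 3 (S)-4-benzyl-3-(pent-4-enoyl)oxazolidin-2-one; 5 4-(tert-butyldimethylsilyloxy)-3-methoxybenzaldehyde
Product: 6 (S)-4-benzyl-3-[(2S)-2-[(S)-[4-(tert-butyldimethylsilyloxy)-3-methoxyphenyl](hydroxy)methyl]pent-4-enoyl]oxazolidin-2-one
Conditions: Bu2BOTf, i-Pr2NEt, CH2Cl2, 0 °C; then 5, −78 to 0 °C; pH 7 buffer, MeOH, H2O2, 0 °C
Reagents that add atoms: none
Why: In this Evans syn-aldol reaction the Z-boron enolate should react through a closed chair transition state on the face away from the benzyl group, which sets the α-carbon (the later C3) as S and the carbinol carbon syn to it, the latter being dispensable.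

Step 4
Reactants: 6 syn-aldol imide
Product: 7 (1S,2R)-1-[4-(tert-butyldimethylsilyloxy)-3-methoxyphenyl]-2-(prop-2-enyl)propane-1,3-diol
Conditions: LiBH4, MeOH (1 equiv), THF, 0 °C
Reagents that add atoms: none
Why: Reductive cleavage of the N-acyl oxazolidinone with LiBH4 should give the primary alcohol and return the auxiliary without touching the alkene, the aryl silyl ether or the stereocenters (the descriptor at the later C3 changes from S to R by priority only).

Step 5
Reactants: 7 diol
Product: 8 (4R,5S)-5-[4-(tert-butyldimethylsilyloxy)-3-methoxyphenyl]-4-(hydroxymethyl)tetrahydrofuran-2-ol (anomer mixture)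
Conditions: OsO4 (cat.), NaIO4, 2,6-lutidine, dioxane/H2O, rt
Reagents that add atoms: sodium periodate, [Na+].[O-]I(=O)(=O)=O (terminal oxygen source, delivered through OsO4, O=[Os](=O)(=O)=O)
Why: Lemieux–Johnson cleavage of the terminal alkene should give the γ-hydroxy aldehyde, which closes spontaneously to the five-membered lactol (the temporary ring), while the 1,3-diol is inert to periodate and no stereocenter of consequence is touched.

Step 6
Reactants: 9 syringaldehyde
Product: 10 4-(tert-butyldimethylsilyloxy)-3,5-dimethoxybenzaldehyde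
Conditions: TBSCl, imidazole, DMF, rt
Reagents that add atoms: tert-butyldimethylsilyl chloride, CC(C)(C)[Si](C)(C)Cl
Why: Silylation removes the acidic para-hydroxyl, which as a phenoxide would shut down the electrophilicity of the aldehyde in the condensation.

Step 7
Reactants: 8 lactol; 10 4-(tert-butyldimethylsilyloxy)-3,5-dimethoxybenzaldehyde
Product: 12 (3R,4S)-6-(tert-butyldimethylsilyloxy)-4-[4-(tert-butyldimethylsilyloxy)-3-methoxyphenyl]-3-(hydroxymethyl)-5,7-dimethoxy-3,4-dihydronaphthalene-2-carbaldehyde, via E-enal 11 (not isolated)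
Conditions: pyrrolidine (0.3 equiv), PhCO2H (0.3 equiv), toluene, 50 °C; then TFA (10 equiv), CH2Cl2, 0 °C to rt; NaHCO3, MeOH/H2O work-up
Reagents that add atoms: none
Why: Proposed new method: pyrrolidine should open lactol 8 to the enamine of the hydroxy aldehyde, which adds to the iminium ion of 10 and loses the amine (Mannich–elimination form of a crossed aldol condensation) to give E-enal 11 with the new C1=C2 bond and ring A cis to C3; TFA then ionizes the C4–O bond, benzylic and para to the silyloxy oxygen of the guaiacyl ring, and the cation is captured by C4a of ring A. The closest known reaction types are the amine-catalysed crossed aldol condensation of aliphatic with aromatic aldehydes and the acid-mediated Friedel–Crafts cyclization of α-arylidene-β-(α-hydroxybenzyl)-γ-butyrolactones to trans-1-aryl-1,2-dihydronaphthalenes; what is new is the telescoped [3+3] union from an unprotected lactol at the aldehyde oxidation level. Ring B is the only ring closed, in a 6-exo-trig attack of the arene on the planar benzylic cation, while the temporary tetrahydrofuran ring is opened. The C4 stereocenter is controlled by C3: the planar cation should be attacked in a half-chair transition state that places the aryl group trans to the C3 hydroxymethyl group, so either carbinol epimer converges on the (3R,4S) product, and C3 itself is neither enolizable nor allylic to a leaving group. The step needs crossed over self-condensation (helped by the low concentration of free aldehyde from the lactol and by the β-branch), E geometry (the thermodynamic isomer, which is the one that puts ring A next to C3) and attack at C4a (the two ortho positions of ring A are equivalent and each is activated by one ortho and one para methoxy group).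

Step 8
Reactants: 12 bis-silyl dihydronaphthalene aldehyde
Product: 13 (3R,4S)-6-hydroxy-4-(4-hydroxy-3-methoxyphenyl)-3-(hydroxymethyl)-5,7-dimethoxy-3,4-dihydronaphthalene-2-carbaldehyde
Conditions: Bu4NF, AcOH, THF, 0 °C, argon
Reagents that add atoms: none
Why: Fluoride-mediated desilylation should cleave both aryl silyl ethers, and the acetic acid buffer keeps the phenols protonated so that the doubly benzylic C4–H and the enal are left alone and both stereocenters stay intact.

**Compound list**

1 | (S)-4-benzyloxazolidin-2-one | O=C1N[C@@H](Cc2ccccc2)CO1 | starting material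
2 | pent-4-enoyl chloride | C=CCCC(Cl)=O | starting material
3 | (S)-4-benzyl-3-(pent-4-enoyl)oxazolidin-2-one | C=CCCC(=O)N1[C@@H](Cc2ccccc2)COC1=O | intermediate
4 | vanillin (4-hydroxy-3-methoxybenzaldehyde) | COc1cc(C=O)ccc1O | starting material
5 | 4-(tert-butyldimethylsilyloxy)-3-methoxybenzaldehyde | COc1cc(C=O)ccc1O[Si](C)(C)C(C)(C)C | intermediate
6 | (S)-4-benzyl-3-[(2S)-2-[(S)-[4-(tert-butyldimethylsilyloxy)-3-methoxyphenyl](hydroxy)methyl]pent-4-enoyl]oxazolidin-2-one | C=CC[C@H](C(=O)N1[C@@H](Cc2ccccc2)COC1=O)[C@H](O)c3ccc(O[Si](C)(C)C(C)(C)C)c(OC)c3 | intermediate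
7 | (1S,2R)-1-[4-(tert-butyldimethylsilyloxy)-3-methoxyphenyl]-2-(prop-2-enyl)propane-1,3-diol | C=CC[C@H](CO)[C@H](O)c1ccc(O[Si](C)(C)C(C)(C)C)c(OC)c1 | intermediate
8 | (4R,5S)-5-[4-(tert-butyldimethylsilyloxy)-3-methoxyphenyl]-4-(hydroxymethyl)tetrahydrofuran-2-ol, anomer mixture | OC[C@H]1CC(O)O[C@@H]1c2ccc(O[Si](C)(C)C(C)(C)C)c(OC)c2 | intermediate
9 | syringaldehyde (4-hydroxy-3,5-dimethoxybenzaldehyde) | COc1cc(C=O)cc(OC)c1O | starting material
10 | 4-(tert-butyldimethylsilyloxy)-3,5-dimethoxybenzaldehyde | COc1cc(C=O)cc(OC)c1O[Si](C)(C)C(C)(C)C | intermediate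
11 | (2E,3R,4S)-2-[[4-(tert-butyldimethylsilyloxy)-3,5-dimethoxyphenyl]methylidene]-4-[4-(tert-butyldimethylsilyloxy)-3-methoxyphenyl]-4-hydroxy-3-(hydroxymethyl)butanal | O=C/C(=C/c1cc(OC)c(O[Si](C)(C)C(C)(C)C)c(OC)c1)[C@H](CO)[C@H](O)c2ccc(O[Si](C)(C)C(C)(C)C)c(OC)c2 | intermediate
12 | (3R,4S)-6-(tert-butyldimethylsilyloxy)-4-[4-(tert-butyldimethylsilyloxy)-3-methoxyphenyl]-3-(hydroxymethyl)-5,7-dimethoxy-3,4-dihydronaphthalene-2-carbaldehyde | COc1cc([C@H]2c3c(cc(OC)c(O[Si](C)(C)C(C)(C)C)c3OC)C=C(C=O)[C@@H]2CO)ccc1O[Si](C)(C)C(C)(C)C | intermediate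
13 | (3R,4S)-6-hydroxy-4-(4-hydroxy-3-methoxyphenyl)-3-(hydroxymethyl)-5,7-dimethoxy-3,4-dihydronaphthalene-2-carbaldehyde | COc1cc([C@H]2c3c(cc(OC)c(O)c3OC)C=C(C=O)[C@@H]2CO)ccc1O | target

**Count and risks**

Total steps: 8. Longest linear sequence: 6 (steps 1, 3, 4, 5, 7, 8).

Steps most likely to fail:

1. Step 7. The lactol-derived enamine may self-condense or stall before adding to the hindered, electron-rich aldehyde. In the acid stage the benzylic cation may lose the C3 proton (diene formation and loss of the stereocenter) or be trapped by the carbonyl oxygen (furan formation) instead of closing ring B. The fallback uses known reaction types in separate, protected steps and sets out from diol 7. The diol would be tied up with 2,2-dimethoxypropane and PPTS in CH2Cl2 as the acetonide, (4S,5R)-4-[4-(tert-butyldimethylsilyloxy)-3-methoxyphenyl]-2,2-dimethyl-5-(prop-2-enyl)-1,3-dioxane F1. Cleavage of F1 with OsO4 (cat.), NaIO4 and 2,6-lutidine should give the aldehyde that cannot lactolize, 2-[(4S,5R)-4-[4-(tert-butyldimethylsilyloxy)-3-methoxyphenyl]-2,2-dimethyl-1,3-dioxan-5-yl]acetaldehyde F2. F2 would be condensed with 10 in an isolated crossed aldol condensation through its preformed pyrrolidine enamine (pyrrolidine, AcOH, toluene, molecular sieves, 60 °C) to the E-enal, (E)-2-[(4S,5R)-4-[4-(tert-butyldimethylsilyloxy)-3-methoxyphenyl]-2,2-dimethyl-1,3-dioxan-5-yl]-3-[4-(tert-butyldimethylsilyloxy)-3,5-dimethoxyphenyl]prop-2-enal F3. Treatment of purified F3 with TFA in wet CH2Cl2 at 0 °C should ionize the benzylic C–O bond of the dioxane, close ring B by Friedel–Crafts alkylation and release acetone, returning to the route at 12.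

2. Step 8. Under fluoride the phenoxide of the product may trigger air oxidation (aromatization of ring B) or quinone methide chemistry at the doubly benzylic C4. The fallback moves the deprotection ahead of the ring construction and sets out from lactol 8. Desilylation with Bu4NF and AcOH in THF at 0 °C should give the robust free-phenol lactol, (4R,5S)-5-(4-hydroxy-3-methoxyphenyl)-4-(hydroxymethyl)tetrahydrofuran-2-ol F4. F4 and syringaldehyde 9 would then be taken through the amine/acid sequence (piperidinium acetate, toluene, then mild acid), passing the free-phenol enal, (2E,3R,4S)-4-hydroxy-2-[(4-hydroxy-3,5-dimethoxyphenyl)methylidene]-4-(4-hydroxy-3-methoxyphenyl)-3-(hydroxymethyl)butanal F5, in which the free para-hydroxyl lets C4 ionize through a p-quinone methide. The route is rejoined at 13 with no final deprotection.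

3. Step 4. The electron-rich benzylic aldolate may fragment by retro-aldol cleavage under the basic hydride conditions, or hydride may attack the ring carbonyl of the auxiliary. The fallback blocks the aldol hydroxyl first and sets out from 6. Silylation with TESOTf and 2,6-lutidine in CH2Cl2 at −78 °C should give the triethylsilyl ether, (S)-4-benzyl-3-[(2S)-2-[(S)-[4-(tert-butyldimethylsilyloxy)-3-methoxyphenyl](triethylsilyloxy)methyl]pent-4-enoyl]oxazolidin-2-one F6. Reduction with LiBH4 and MeOH in THF then gives the primary alcohol, (2R)-2-[(S)-[4-(tert-butyldimethylsilyloxy)-3-methoxyphenyl](triethylsilyloxy)methyl]pent-4-en-1-ol F7. Mild aqueous acid (AcOH, THF, H2O, rt) removes the alkyl silyl ether in the presence of the aryl one and returns to the route at 7; any epimerization at the carbinol carbon there is harmless because step 7 erases that center.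

Further compounds
F1 | step 7 | (4S,5R)-4-[4-(tert-butyldimethylsilyloxy)-3-methoxyphenyl]-2,2-dimethyl-5-(prop-2-enyl)-1,3-dioxane | C=CC[C@@H]1COC(C)(C)O[C@@H]1c2ccc(O[Si](C)(C)C(C)(C)C)c(OC)c2
F2 | step 7 | 2-[(4S,5R)-4-[4-(tert-butyldimethylsilyloxy)-3-methoxyphenyl]-2,2-dimethyl-1,3-dioxan-5-yl]acetaldehyde | O=CC[C@@H]1COC(C)(C)O[C@@H]1c2ccc(O[Si](C)(C)C(C)(C)C)c(OC)c2
F3 | step 7 | (E)-2-[(4S,5R)-4-[4-(tert-butyldimethylsilyloxy)-3-methoxyphenyl]-2,2-dimethyl-1,3-dioxan-5-yl]-3-[4-(tert-butyldimethylsilyloxy)-3,5-dimethoxyphenyl]prop-2-enal | O=C/C(=C/c1cc(OC)c(O[Si](C)(C)C(C)(C)C)c(OC)c1)[C@@H]2COC(C)(C)O[C@@H]2c3ccc(O[Si](C)(C)C(C)(C)C)c(OC)c3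
F4 | step 8 | (4R,5S)-5-(4-hydroxy-3-methoxyphenyl)-4-(hydroxymethyl)tetrahydrofuran-2-ol, anomer mixture | OC[C@H]1CC(O)O[C@@H]1c2ccc(O)c(OC)c2
F5 | step 8 | (2E,3R,4S)-4-hydroxy-2-[(4-hydroxy-3,5-dimethoxyphenyl)methylidene]-4-(4-hydroxy-3-methoxyphenyl)-3-(hydroxymethyl)butanal | O=C/C(=C/c1cc(OC)c(O)c(OC)c1)[C@H](CO)[C@H](O)c2ccc(O)c(OC)c2
F6 | step 4 | (S)-4-benzyl-3-[(2S)-2-[(S)-[4-(tert-butyldimethylsilyloxy)-3-methoxyphenyl](triethylsilyloxy)methyl]pent-4-enoyl]oxazolidin-2-one | C=CC[C@H](C(=O)N1[C@@H](Cc2ccccc2)COC1=O)[C@H](O[Si](CC)(CC)CC)c3ccc(O[Si](C)(C)C(C)(C)C)c(OC)c3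
F7 | step 4 | (2R)-2-[(S)-[4-(tert-butyldimethylsilyloxy)-3-methoxyphenyl](triethylsilyloxy)methyl]pent-4-en-1-ol | C=CC[C@H](CO)[C@H](O[Si](CC)(CC)CC)c1ccc(O[Si](C)(C)C(C)(C)C)c(OC)c1
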